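Atoms carry drimane numbering throughout: C1–C10 are the decalin carbons, C11 is the bridge carbon on C9, C12 the methyl on C8, C13 and C14 the methyls on C4, C15 the methyl on C10; primed numbers denote the second half. Compound numbers refer to the list after the steps. Step 2 joins two molecules of 4; from step 3 on, every operation acts on both halves at once.

## Analysis of the target

The target 21 is a C30H50 hydrocarbon of the onocerane type: two identical trans-fused decalins (rings A and B, and their primed counterparts) joined by a saturated two-carbon bridge C11–C11' between C9 and C9'. Each half carries a tetrasubstituted C8=C9 alkene with a methyl group on C8, a gem-dimethyl group on C4 and an angular methyl group on C10. The only stereocentres are C5 and C10 in each half, all four S. Within a half the C10 methyl and the C5 hydrogen are trans, and the two halves are homochiral, so the molecule is C2-symmetric and not meso. The only functional groups are the two tetrasubstituted alkenes; under acid they can protonate to C8 or C9 cations that invite a 1,2-shift of the C10 methyl group, so cationic chemistry late in the route is unwelcome. The difficulty lies in the congested C4–C5–C10–C9 array (quaternary, tertiary, quaternary stereocentre, fully substituted sp2 carbon), which has to be built twice with absolute control and no heteroatom left behind. The strategy rests on the observation that ring B (C5–C10) has the substitution pattern of a 1,2,3-trisubstituted benzene: C10 bears C1, C9 bears the bridge, C8 bears a methyl group, C6 and C7 are unsubstituted, and the one remaining substituent, C4 on C5, can be attached after the ring has been dearomatised. Ring B therefore maps onto a 2,3-dialkylbenzoic acid whose carboxyl carbon is C1, and the C11–C11' bridge onto a bibenzyl bond.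

## Retrosynthetic reasoning

21 from 20. The last operation should not be able to touch the tetrasubstituted alkenes. Ring A is therefore given a cis-disubstituted C1=C2 double bond in 20, which a heterogeneous hydrogenation can saturate selectively on steric grounds. This costs one step and lets ring A be closed by alkene-forming chemistry.

20 from 19. The C1=C2 and C1'=C2' bonds are cut. C1 is the former carboxyl carbon on C10 and C2 is the terminus of the side chain on C5, so both can be brought to the aldehyde level, and a reductive carbonyl coupling joins them without an extra carbon. The forward reaction must close two six-membered rings in the tetra-aldehyde 19 in preference to coupling across the bridge; the 1,6-relationship within each half favours this.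

19 from 18 and 17. These are oxidation-level adjustments. The four formyl groups come from the four primary alcohols of 18. The C1 alcohol comes from reductive cleavage of the carboxamide in 17, which also returns the auxiliary 2. The amide is kept until this point because it is the bulky group that steers the earlier addition at C5.

17 from 16, 14 and 12. The C7 carbonyl of 12 has served its purpose and must go without moving the C8=C9 bond. Conversion into the dithioketal 14 and later nickel desulfurisation does this without a cation at C7 or C9. Because nickel would also saturate a vinyl group, the terminal alkene of the side chain is first converted by hydroboration and oxidation into the C2 alcohol of 16, which the later coupling needs anyway.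

12 from 10 and 11. The C4–C5 and C4'–C5' bonds are cut. C2, C3, C4 and both methyl groups on C4 arrive together from the allylsilane 11, which reacts through its γ-carbon and so delivers the quaternary C4 directly onto C5. The C7 carbonyl of the cross-conjugated dienone 10 activates C5. The other β-carbon, C9, is fully substituted and should not compete. The forward reaction has to set C5 on the face of the C10 methyl group, anti to the carboxamide, which becomes the trans ring fusion.

10 from 9. C7 is the doubly allylic methylene of the cyclohexa-1,4-diene 9 and is the obvious site for oxidation. Because C10 is quaternary, the ring cannot aromatise and a dienone results.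

9 from 6 and 7. This is the central disconnection: the C10–C15 and C10'–C15' bonds are cut and both rings are returned to the aromatic state. In the forward direction a dissolving-metal reduction of each benzamide ring of 6 with one proton per ring gives the amide enolate 8, whose nucleophilic carbon is C10 and which 7 methylates. The residual unsaturation falls on C5=C6 and on the alkyl-bearing C8=C9 bond, so the tetrasubstituted alkene of the target appears at the correct position from the start. The chiral amide controls C10.

6 from 4. The C11–C11' bond is cut at the centre of the bibenzyl, which divides 6 into two molecules of 4. The ortho methyl group of 4 is acidified by the neighbouring amide, and oxidative coupling of two molecules of the benzylic lithium compound 5 makes the symmetric bond in one operation. The saturated bridge also insulates the two rings so that each behaves independently in the reduction.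

4 from 1 and 2. The amide bond is cut, giving the commercial acid 1 and the commercial auxiliary 2.

## Alternatives that were turned down

Alternative 1: The C9–C11 and C9'–C11' bonds are cut, so that the bridge comes from dilithium acetylide A3 and each decalin from the trans-decalone A2. In the forward key step A3 adds twice to the C9 carbonyl of A2 to give the ynediol A1; alkyne hydrogenation and twofold dehydration towards C8 would follow. In its favour, it is highly convergent, and C5 and C10 arrive already set in A2, so the trans ring fusion is never at risk; on convergence it is stronger than the chosen route. Against it, the C9 carbonyl of A2 is flanked by the quaternary C10 and an enolisable C8 methine, so the second addition, by an acetylide that already carries a hindered alkoxide, competes poorly with enolisation. More seriously, the end game must remove two tertiary C9 hydroxyl groups. An elimination with cationic character generates a C9 cation next to the quaternary C10, which is the classical trigger for a 1,2-methyl shift, and it also offers the exocyclic C9=C11 alkene as a competing outcome. A2 itself needs a multi-step enantioselective preparation, which consumes the apparent brevity. The chosen route offers in its place an alkene whose position is fixed by the regiochemistry of the arene reduction, with no cation at C9 at any stage, and it starts from a cheap achiral acid.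

Alternative 2: The C5–C6 and C5'–C6' bonds are cut, giving the twelve-carbon bis-Grignard reagent A5 and two molecules of the enone A6. In the forward key step CuBr·SMe2 A7 (monovalent copper), combined with a chiral ferrocenyl diphosphine, adds both ends of A5 to A6 to give the diketone A4, which already holds all thirty carbons. In its favour, this is the most step-economical way to assemble the skeleton, and it sets C5 by catalysis, not with an auxiliary; on both points it is stronger than the chosen route. Against it, the β-carbon of A6 sits between a quaternary carbon and an α-methylated enone carbon. Such acceptors react slowly in copper-catalysed asymmetric Grignard additions, 1,2-addition competes, and the reaction must succeed twice on one reagent. Ring B and C10 are still missing in A4. They would have to be made by forming C9–C10 through a tertiary C10 cation attacked by the C8=C9 alkene, twice, with control of ring fusion and of the alkene position among several isomers, and the C1 oxygen must then be removed. The chosen route never has to close ring B, because ring B is the arene, and it sets C10 by an auxiliary-controlled alkylation of a well-defined enolate.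

Alternative 3: The C5–C10 and C6–C7 bonds of both halves are cut, unravelling all four rings to the acyclic bis-trienal A9. In the forward key step a chiral imidazolidinone salt activates each enal as its iminium ion, and each C7=C8–C9=C10 diene adds to its C5=C6 dienophile to give the tetracyclic dialdehyde A8. In its favour, four rings and all four ring-fusion stereocentres form in one catalytic step, and the cycloaddition places the C8=C9 alkene correctly by its own mechanism. On ring count it is clearly stronger than the chosen route and on alkene placement it is equal. Against it, the diene terminus C10 is fully substituted and must become a quaternary centre while bonding to C5, which is neopentylic next to the gem-dimethyl C4. The inside methyl group on C10 destabilises the s-cis diene, and hindered β-substituted enals are slow partners in iminium catalysis. A9 needs two stereodefined tetrasubstituted alkenes and is reached only by a long linear sequence, and the two formyl groups on C6 and C6' must afterwards be excised. The chosen route offers a precursor made in two steps and a key step that forms only two bonds but does so in a well-understood manner, leaving ring A to conventional chemistry.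

Key step: step 3

Assumption: in the potassium-chelated enolate of the (S)-configured amide, iodomethane is taken to enter anti to the methoxymethyl arm and thereby to give the (10S,10'S) configuration drawn for 9.

## Steps

Step 1
Reactants: 1 2,3-dimethylbenzoic acid; 2 (S)-2-(methoxymethyl)pyrrolidine
Product: 4 (S)-(2,3-dimethylphenyl)[2-(methoxymethyl)pyrrolidin-1-yl]methanone, via 2,3-dimethylbenzoyl chloride 3 (not isolated)
Conditions: (COCl)2, DMF (cat.), CH2Cl2, 0 °C → rt; evaporate; 2, Et3N, CH2Cl2, 0 °C → rt
Reagents that add atoms: oxalyl chloride, `ClC(=O)C(=O)Cl` (supplies only the chlorine of 3)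
Why: Acid chloride formation and Schotten–Baumann-type acylation of a secondary amine; the acid chloride overcomes the hindrance of the ortho-substituted acid, and the stereocentre of 2 is not involved.

Step 2
Reactants: 4 (S)-(2,3-dimethylphenyl)[2-(methoxymethyl)pyrrolidin-1-yl]methanone (two molecules per molecule of product)
Product: 6 1,2-bis{2-methyl-6-[(S)-2-(methoxymethyl)pyrrolidine-1-carbonyl]phenyl}ethane, via benzylic lithium compound 5 (not isolated)
Conditions: LiN(iPr)2 (1.1 equiv), THF, −78 °C; CuCl2 (anhydrous, 1.1 equiv), −78 °C → rt
Reagents that add atoms: second molecule of 4 (S)-(2,3-dimethylphenyl)[2-(methoxymethyl)pyrrolidin-1-yl]methanone, `Cc1cccc(C(=O)N2CCC[C@H]2COC)c1C`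
Why: Lateral lithiation: the tertiary amide directs and stabilises deprotonation of the ortho methyl group only, the meta methyl group being unactivated. Divalent copper then oxidises the benzylic organolithium 5, and two benzylic units join through their CH2 carbons to form the C11–C11' bond (oxidative homocoupling of an organolithium). The step is a dimerisation, so both halves of 6, each with its amide and auxiliary, come from 4.

Step 3
Reactants: 6 1,2-bis{2-methyl-6-[(S)-2-(methoxymethyl)pyrrolidine-1-carbonyl]phenyl}ethane; 7 iodomethane
Product: 9 1,2-bis{(6S)-2,6-dimethyl-6-[(S)-2-(methoxymethyl)pyrrolidine-1-carbonyl]cyclohexa-1,4-dien-1-yl}ethane, via dipotassium bis(amide enolate) 8 (not isolated)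
Conditions: K (2.2–2.5 equiv per ring), NH3(l)/THF, t-BuOH (1.0 equiv per ring), −78 °C; piperylene; 7 (excess), −78 °C; NH4Cl
Reagents that add atoms: iodomethane 7, `CI`
Why: Each benzamide ring takes up an electron, the radical anion is protonated by tert-butanol at C7 (para to the carboxamide), and a second electron gives the potassium amide enolate 8, whose α-carbon is C10. With one proton per ring no acid remains, so the enolate persists until the excess metal is discharged, and iodomethane then alkylates C10 and not the vinylogous positions C6 or C8. The closest known reaction type is the asymmetric Birch reduction–alkylation of chiral 2-alkylbenzamides of prolinol ethers to cyclohexa-1,4-dienes with a quaternary carbon. No ring is closed; the C10–C15 and C10'–C15' bonds and two stereocentres are formed. Each C10 is controlled by the auxiliary: potassium bridges the enolate oxygen and the ether oxygen, the methoxymethyl arm shields one face, and the electrophile enters from the other. The step needs ipso/para regiochemistry of reduction, which the electron-withdrawing amide and the donor alkyl groups on C8 and C9 secure, so that the unsaturation is left at C5=C6 and C8=C9. It also needs a stop at the dihydro stage, secured by the stoichiometric proton source and low temperature, and the same facial sense in both rings, secured by the saturated bridge that lets each ring react like the monomeric benzamide. A single facial error gives a diastereomer, not the enantiomer, so chromatographic removal of the minor isomer should raise the stereochemical purity of 9.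

Step 4
Reactants: 9 1,2-bis{(6S)-2,6-dimethyl-6-[(S)-2-(methoxymethyl)pyrrolidine-1-carbonyl]cyclohexa-1,4-dien-1-yl}ethane
Product: 10 1,2-bis{(6S)-2,6-dimethyl-6-[(S)-2-(methoxymethyl)pyrrolidine-1-carbonyl]-3-oxocyclohexa-1,4-dien-1-yl}ethane
Conditions: t-BuOOH (excess), (C5H5NH)2Cr2O7 (cat.), Celite, benzene, rt
Reagents that add atoms: tert-butyl hydroperoxide, `CC(C)(C)OO`
Why: Chromium-mediated radical allylic oxidation with tert-butyl hydroperoxide: the doubly allylic C7–H bonds are the weakest in the molecule, and the intermediate mixed peroxide loses tert-butanol to give the ketone. C10 is quaternary, so the ring cannot aromatise and the cross-conjugated cyclohexa-2,5-dienone results.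

Step 5
Reactants: 10 1,2-bis{(6S)-2,6-dimethyl-6-[(S)-2-(methoxymethyl)pyrrolidine-1-carbonyl]-3-oxocyclohexa-1,4-dien-1-yl}ethane; 11 trimethyl(3-methylbut-2-en-1-yl)silane
Product: 12 1,2-bis{(5S,6S)-2,6-dimethyl-5-(2-methylbut-3-en-2-yl)-6-[(S)-2-(methoxymethyl)pyrrolidine-1-carbonyl]-3-oxocyclohex-1-en-1-yl}ethane
Conditions: TiCl4 (excess), 11, CH2Cl2, −78 → −40 °C; aq. NaHCO3
Reagents that add atoms: trimethyl(3-methylbut-2-en-1-yl)silane 11, `CC(C)=CC[Si](C)(C)C`
Why: Hosomi–Sakurai conjugate allylation: the allylsilane attacks through its γ-carbon, so the 1,1-dimethylallyl group (C4 with both methyls, C3, C2) is delivered to C5, the β-CH of the disubstituted enone arm; the other β-carbon, C9, is fully substituted. The nucleophile should enter anti to the titanium-bound carboxamide and syn to the smaller C10 methyl group, which sets C5 as S with C5–H trans to the C10 methyl group. Protonation of the titanium enolate at C6 leaves the C7 ketone conjugated with C8=C9.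

Step 6
Reactants: 12 1,2-bis{(5S,6S)-2,6-dimethyl-5-(2-methylbut-3-en-2-yl)-6-[(S)-2-(methoxymethyl)pyrrolidine-1-carbonyl]-3-oxocyclohex-1-en-1-yl}ethane; 13 ethane-1,2-dithiol
Product: 14 1,2-bis{(8S,9S)-6,8-dimethyl-9-(2-methylbut-3-en-2-yl)-8-[(S)-2-(methoxymethyl)pyrrolidine-1-carbonyl]-1,4-dithiaspiro[4.5]dec-6-en-7-yl}ethane (the C7 and C7' dithiolane of 12)
Conditions: 13, BF3·OEt2, CH2Cl2, 0 °C → rt
Reagents that add atoms: ethane-1,2-dithiol 13, `SCCS`
Why: Lewis-acid-promoted dithioketalisation of the enone carbonyl; the fully substituted β-carbon C9 blocks thiol conjugate addition, and the C8=C9 bond is already in its most stable position and should not migrate.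

Step 7
Reactants: 14 the C7 and C7' dithiolane of 12
Product: 16 1,2-bis{(8S,9S)-9-(4-hydroxy-2-methylbutan-2-yl)-6,8-dimethyl-8-[(S)-2-(methoxymethyl)pyrrolidine-1-carbonyl]-1,4-dithiaspiro[4.5]dec-6-en-7-yl}ethane, via bis(B-alkyl-9-borabicyclononane) 15 (not isolated)
Conditions: 9-BBN, THF, 0 °C → rt; NaOH (aq.), H2O2, 0 °C
Reagents that add atoms: 9-borabicyclo[3.3.1]nonane, `B1C2CCCC1CCC2` (boron unit of 15 only); hydrogen peroxide, `OO`
Why: Hydroboration–oxidation: the hindered borane adds anti-Markovnikov to the monosubstituted alkene only, leaving the tetrasubstituted C8=C9 bond and the shielded tertiary amide untouched. Alkaline peroxide at 0 °C oxidises the C–B bond much faster than thioether sulfur, placing the hydroxyl group on C2.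

Step 8
Reactants: 16 the C2 and C2' diol bearing the dithiolanes
Product: 17 1,2-bis{(5S,6S)-5-(4-hydroxy-2-methylbutan-2-yl)-2,6-dimethyl-6-[(S)-2-(methoxymethyl)pyrrolidine-1-carbonyl]cyclohex-1-en-1-yl}ethane
Conditions: Raney Ni (W-2), EtOH, reflux
Reagents that add atoms: none
Why: Raney nickel hydrogenolysis of both C–S bonds (Mozingo-type desulfurisation) turns C7 into a methylene group; the tetrasubstituted alkene is neither hydrogenated nor offered a more stable position, as in the classical conversion of enone dithioketals into alkenes.

Step 9
Reactants: 17 1,2-bis{(5S,6S)-5-(4-hydroxy-2-methylbutan-2-yl)-2,6-dimethyl-6-[(S)-2-(methoxymethyl)pyrrolidine-1-carbonyl]cyclohex-1-en-1-yl}ethane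
Product: 18 1,2-bis{(5S,6S)-6-(hydroxymethyl)-5-(4-hydroxy-2-methylbutan-2-yl)-2,6-dimethylcyclohex-1-en-1-yl}ethane
Conditions: LiNH2BH3 (from BH3·NH3 and LiN(iPr)2), THF, 0 → 66 °C; aq. HCl, then NaOH
Reagents that add atoms: none
Why: Reductive C–N cleavage of a tertiary amide to the primary alcohol by lithium amidotrihydroborate, a small and strongly nucleophilic hydride donor suited to α-quaternary amides; the hemiaminal intermediate collapses to the aldehyde, which is reduced further, and 2 is released for recovery. C5 and C10 are not affected.

Step 10
Reactants: 18 1,2-bis{(5S,6S)-6-(hydroxymethyl)-5-(4-hydroxy-2-methylbutan-2-yl)-2,6-dimethylcyclohex-1-en-1-yl}ethane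
Product: 19 1,2-bis{(5S,6S)-6-formyl-2,6-dimethyl-5-(2-methyl-4-oxobutan-2-yl)cyclohex-1-en-1-yl}ethane
Conditions: Dess–Martin periodinane, CH2Cl2, 0 °C → rt
Reagents that add atoms: none
Why: Dess–Martin oxidation of all four primary alcohols under near-neutral conditions, which should avoid aldol closure between C3 and the C1 formyl group; C10 is quaternary and cannot epimerise.

Step 11
Reactants: 19 1,2-bis{(5S,6S)-6-formyl-2,6-dimethyl-5-(2-methyl-4-oxobutan-2-yl)cyclohex-1-en-1-yl}ethane
Product: 20 1,2-bis[(4aS,8aS)-2,5,5,8a-tetramethyl-3,4,4a,5,6,8a-hexahydronaphthalen-1-yl]ethane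
Conditions: TiCl3(DME)1.5, Zn–Cu, DME, reflux; slow addition of 19 (high dilution)
Reagents that add atoms: none
Why: McMurry coupling: low-valent titanium joins the C1 and C2 formyl groups of each half by pinacol coupling and deoxygenates the titanium diolate to the cis C1=C2 alkene. The 1,6-relationship makes closure of the six-membered ring A faster than coupling across the bridge, and high dilution suppresses oligomers. The trans ring fusion is already fixed by C5 and C10, and no new stereocentre forms.

Step 12
Reactants: 20 1,2-bis[(4aS,8aS)-2,5,5,8a-tetramethyl-3,4,4a,5,6,8a-hexahydronaphthalen-1-yl]ethane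
Product: 21 1,2-bis[(4aS,8aS)-2,5,5,8a-tetramethyl-3,4,4a,5,6,7,8,8a-octahydronaphthalen-1-yl]ethane
Conditions: H2 (1 atm), Pd/C, EtOAc, rt
Reagents that add atoms: none
Why: Heterogeneous catalytic hydrogenation saturates only the disubstituted C1=C2 and C1'=C2' alkenes; the tetrasubstituted C8=C9 alkenes are too hindered to be reduced under these conditions.

## Compound list

1 | 2,3-dimethylbenzoic acid | `Cc1cccc(C(=O)O)c1C` | starting material
2 | (S)-2-(methoxymethyl)pyrrolidine | `COC[C@@H]1CCCN1` | starting material
3 | 2,3-dimethylbenzoyl chloride | `Cc1cccc(C(=O)Cl)c1C` | intermediate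
4 | (S)-(2,3-dimethylphenyl)[2-(methoxymethyl)pyrrolidin-1-yl]methanone | `Cc1cccc(C(=O)N2CCC[C@H]2COC)c1C` | intermediate
5 | {2-methyl-6-[(S)-2-(methoxymethyl)pyrrolidine-1-carbonyl]benzyl}lithium | `[Li]Cc1c(C)cccc1C(=O)N1CCC[C@H]1COC` | intermediate
6 | 1,2-bis{2-methyl-6-[(S)-2-(methoxymethyl)pyrrolidine-1-carbonyl]phenyl}ethane | `COC[C@@H]1CCCN1C(=O)c1cccc(C)c1CCc1c(C)cccc1C(=O)N1CCC[C@H]1COC` | intermediate
7 | iodomethane | `CI` | starting material
8 | dipotassium bis(amide enolate) of the twofold 1,4-dihydro compound (enolate carbon C10, C7 protonated) | `C(CC1=C(C)CC=CC1=C([O-])N1CCC[C@H]1COC)C1=C(C)CC=CC1=C([O-])N1CCC[C@H]1COC.[K+].[K+]` | intermediate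
9 | 1,2-bis{(6S)-2,6-dimethyl-6-[(S)-2-(methoxymethyl)pyrrolidine-1-carbonyl]cyclohexa-1,4-dien-1-yl}ethane | `C(CC1=C(C)CC=C[C@]1(C)C(=O)N1CCC[C@H]1COC)C1=C(C)CC=C[C@]1(C)C(=O)N1CCC[C@H]1COC` | intermediate
10 | 1,2-bis{(6S)-2,6-dimethyl-6-[(S)-2-(methoxymethyl)pyrrolidine-1-carbonyl]-3-oxocyclohexa-1,4-dien-1-yl}ethane | `C(CC1=C(C)C(=O)C=C[C@]1(C)C(=O)N1CCC[C@H]1COC)C1=C(C)C(=O)C=C[C@]1(C)C(=O)N1CCC[C@H]1COC` | intermediate
11 | trimethyl(3-methylbut-2-en-1-yl)silane (prenyltrimethylsilane) | `CC(C)=CC[Si](C)(C)C` | starting material
12 | 1,2-bis{(5S,6S)-2,6-dimethyl-5-(2-methylbut-3-en-2-yl)-6-[(S)-2-(methoxymethyl)pyrrolidine-1-carbonyl]-3-oxocyclohex-1-en-1-yl}ethane (side chain on C5 cis to the C10 methyl group) | `C(CC1=C(C)C(=O)C[C@@H](C(C)(C)C=C)[C@]1(C)C(=O)N1CCC[C@H]1COC)C1=C(C)C(=O)C[C@@H](C(C)(C)C=C)[C@]1(C)C(=O)N1CCC[C@H]1COC` | intermediate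
13 | ethane-1,2-dithiol | `SCCS` | starting material
14 | 1,2-bis{(8S,9S)-6,8-dimethyl-9-(2-methylbut-3-en-2-yl)-8-[(S)-2-(methoxymethyl)pyrrolidine-1-carbonyl]-1,4-dithiaspiro[4.5]dec-6-en-7-yl}ethane | `C(CC1=C(C)C2(SCCS2)C[C@@H](C(C)(C)C=C)[C@]1(C)C(=O)N1CCC[C@H]1COC)C1=C(C)C2(SCCS2)C[C@@H](C(C)(C)C=C)[C@]1(C)C(=O)N1CCC[C@H]1COC` | intermediate
15 | bis(B-alkyl-9-borabicyclo[3.3.1]nonane) from hydroboration of both vinyl groups of 14 (boron on C2 and C2') | `C(CC1=C(C)C2(SCCS2)C[C@@H](C(C)(C)CCB2C3CCCC2CCC3)[C@]1(C)C(=O)N1CCC[C@H]1COC)C1=C(C)C2(SCCS2)C[C@@H](C(C)(C)CCB2C3CCCC2CCC3)[C@]1(C)C(=O)N1CCC[C@H]1COC` | intermediate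
16 | 1,2-bis{(8S,9S)-9-(4-hydroxy-2-methylbutan-2-yl)-6,8-dimethyl-8-[(S)-2-(methoxymethyl)pyrrolidine-1-carbonyl]-1,4-dithiaspiro[4.5]dec-6-en-7-yl}ethane | `C(CC1=C(C)C2(SCCS2)C[C@@H](C(C)(C)CCO)[C@]1(C)C(=O)N1CCC[C@H]1COC)C1=C(C)C2(SCCS2)C[C@@H](C(C)(C)CCO)[C@]1(C)C(=O)N1CCC[C@H]1COC` | intermediate
17 | 1,2-bis{(5S,6S)-5-(4-hydroxy-2-methylbutan-2-yl)-2,6-dimethyl-6-[(S)-2-(methoxymethyl)pyrrolidine-1-carbonyl]cyclohex-1-en-1-yl}ethane | `C(CC1=C(C)CC[C@@H](C(C)(C)CCO)[C@]1(C)C(=O)N1CCC[C@H]1COC)C1=C(C)CC[C@@H](C(C)(C)CCO)[C@]1(C)C(=O)N1CCC[C@H]1COC` | intermediate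
18 | 1,2-bis{(5S,6S)-6-(hydroxymethyl)-5-(4-hydroxy-2-methylbutan-2-yl)-2,6-dimethylcyclohex-1-en-1-yl}ethane | `C(CC1=C(C)CC[C@@H](C(C)(C)CCO)[C@]1(C)CO)C1=C(C)CC[C@@H](C(C)(C)CCO)[C@]1(C)CO` | intermediate
19 | 1,2-bis{(5S,6S)-6-formyl-2,6-dimethyl-5-(2-methyl-4-oxobutan-2-yl)cyclohex-1-en-1-yl}ethane | `C(CC1=C(C)CC[C@@H](C(C)(C)CC=O)[C@]1(C)C=O)C1=C(C)CC[C@@H](C(C)(C)CC=O)[C@]1(C)C=O` | intermediate
20 | 1,2-bis[(4aS,8aS)-2,5,5,8a-tetramethyl-3,4,4a,5,6,8a-hexahydronaphthalen-1-yl]ethane | `CC1=C(CCC2=C(C)CC[C@H]3C(C)(C)CC=C[C@]23C)[C@@]2(C)C=CCC(C)(C)[C@@H]2CC1` | intermediate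
21 | 1,2-bis[(4aS,8aS)-2,5,5,8a-tetramethyl-3,4,4a,5,6,7,8,8a-octahydronaphthalen-1-yl]ethane | `CC1=C(CCC2=C(C)CC[C@H]3C(C)(C)CCC[C@]23C)[C@@]2(C)CCCC(C)(C)[C@@H]2CC1` | target

## Step count and risk

Total: 12 steps. Longest linear sequence: 12 steps, from 1 to 21; compounds 2, 7, 11 and 13 enter as purchased reagents.

Step 3 (key step). The methyl group may enter from the wrong face in one or both rings, or with incomplete selectivity. The diene or the amide may be over-reduced if more than one proton per ring is available, the C11–C11' bond may cleave at the radical-anion stage, and conversion of the second ring may stay incomplete. Fallback, from 6 back to 9: the reduction is run with a protic quench (K, NH3, t-BuOH, then NH4Cl) to give the twofold 1,4-dihydro amide F1. F1 is then deprotonated at C10 with LiN(iPr)2 in THF at −78 °C and methylated with 7. The enolate made by deprotonation differs in geometry and aggregation from the one generated in ammonia and is known in this class to expose the other face. Reduction and alkylation are thereby separated and can each be tuned.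

Step 5. Bond formation may be sluggish, because C5 is neopentylic and the attacking carbon is tertiary. Attack may occur from the carboxamide face. The Lewis acid may trigger a dienone–phenol rearrangement with 1,2-shift of the carboxamide, or 11 may be protodesilylated. Fallback, from 10 back to 12: an α-selective 1,2-addition of (3-methylbut-2-en-1-yl)barium chloride to the C7 carbonyl would give the bis(tertiary dienol) F2 with the prenyl group on the face of the C10 methyl group. An anionic oxy-Cope rearrangement (KH, 18-crown-6, THF) would then carry the allyl unit suprafacially to C5 with allylic transposition, creating the 1,1-dimethylallyl group, and protonation of the enolate gives 12. Facial control then rests on the more remote influence of C10 on the addition at C7.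

Step 9. Hydride attack on the shielded carbonyl may be incomplete, or C–O cleavage may win over C–N cleavage and give the tertiary amine. Fallback, from 17 directly to 21: the C2 alcohols are converted into the bis-iodide F3 (I2, PPh3, imidazole). Iodine–lithium exchange with t-BuLi in Et2O–pentane at −78 °C is followed by intramolecular attack of the primary alkyllithium on the neighbouring carboxamide. This closes ring A and, after collapse of the tetrahedral intermediate on work-up, gives the ring-A diketone F4 with loss of 2. Reduction with LiAlH4 gives the diol F5, NaH/CS2/MeI gives the bis-xanthate F6, and Bu3SnH with AIBN in refluxing toluene removes the C1 oxygen to give 21. This forms the C1–C2 bond by anionic acylation and bypasses steps 9 to 12 at the cost of one additional step.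

Step 11. Coupling may occur between molecules or across the bridge, the reaction may stop at the pinacol stage, or the enolisable C2 aldehyde may undergo aldol condensation on Lewis-acidic titanium. Fallback, from 19 back to 20: fourfold methylenation with Ph3P=CH2 gives the tetraene F7, and twofold ring-closing metathesis with the second-generation Grubbs catalyst (H2IMes)(PCy3)Cl2Ru=CHPh in CH2Cl2 at 40 °C joins C1 to C2 in each half with loss of ethene.

Step 2. The benzylic anion may condense with the amide carbonyl of a second molecule, ring lithiation ortho to the amide may compete, or the anion may be chlorinated without coupling. Fallback, from 1 back to 6: the dianion of 1 (carboxylate plus ortho benzylic anion, 2 equiv LiN(iPr)2) is coupled oxidatively (CuCl2 or I2) to the diacid F8, in which the carboxylate cannot act as an electrophile. F8 is converted with oxalyl chloride into the bis(acid chloride) F9 and acylated twice with 2.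

## Further compounds

F1 | step 3 | 1,2-bis{2-methyl-6-[(S)-2-(methoxymethyl)pyrrolidine-1-carbonyl]cyclohexa-1,4-dien-1-yl}ethane (C10 and C10' epimers, erased on enolisation) | `C(CC1=C(C)CC=CC1C(=O)N1CCC[C@H]1COC)C1=C(C)CC=CC1C(=O)N1CCC[C@H]1COC`
F2 | step 5 | 1,2-bis{(6S)-3-hydroxy-2,6-dimethyl-3-(3-methylbut-2-en-1-yl)-6-[(S)-2-(methoxymethyl)pyrrolidine-1-carbonyl]cyclohexa-1,4-dien-1-yl}ethane (prenyl group cis to the C10 methyl group) | `C(CC1=C(C)[C@@](O)(CC=C(C)C)C=C[C@]1(C)C(=O)N1CCC[C@H]1COC)C1=C(C)[C@@](O)(CC=C(C)C)C=C[C@]1(C)C(=O)N1CCC[C@H]1COC`
F3 | step 9 | 1,2-bis{(5S,6S)-5-(4-iodo-2-methylbutan-2-yl)-2,6-dimethyl-6-[(S)-2-(methoxymethyl)pyrrolidine-1-carbonyl]cyclohex-1-en-1-yl}ethane | `C(CC1=C(C)CC[C@@H](C(C)(C)CCI)[C@]1(C)C(=O)N1CCC[C@H]1COC)C1=C(C)CC[C@@H](C(C)(C)CCI)[C@]1(C)C(=O)N1CCC[C@H]1COC`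
F4 | step 9 | 1,2-bis[(4aS,8aS)-2,5,5,8a-tetramethyl-8-oxo-3,4,4a,5,6,7,8,8a-octahydronaphthalen-1-yl]ethane (C1 and C1' ketone) | `CC1=C(CCC2=C(C)CC[C@H]3C(C)(C)CCC(=O)[C@]23C)[C@@]2(C)C(=O)CCC(C)(C)[C@@H]2CC1`
F5 | step 9 | 1,2-bis[(4aS,8aS)-8-hydroxy-2,5,5,8a-tetramethyl-3,4,4a,5,6,7,8,8a-octahydronaphthalen-1-yl]ethane (carbinol epimers at C1 and C1', inconsequential) | `CC1=C(CCC2=C(C)CC[C@H]3C(C)(C)CCC(O)[C@]23C)[C@@]2(C)C(O)CCC(C)(C)[C@@H]2CC1`
F6 | step 9 | bis(O-alkyl S-methyl dithiocarbonate) of F5 | `CC1=C(CCC2=C(C)CC[C@H]3C(C)(C)CCC(OC(=S)SC)[C@]23C)[C@@]2(C)C(OC(=S)SC)CCC(C)(C)[C@@H]2CC1`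
F7 | step 11 | 1,2-bis{(5S,6S)-6-ethenyl-2,6-dimethyl-5-(2-methylpent-4-en-2-yl)cyclohex-1-en-1-yl}ethane | `C(CC1=C(C)CC[C@@H](C(C)(C)CC=C)[C@]1(C)C=C)C1=C(C)CC[C@@H](C(C)(C)CC=C)[C@]1(C)C=C`
F8 | step 2 | 2,2'-(ethane-1,2-diyl)bis(3-methylbenzoic acid) | `O=C(O)c1cccc(C)c1CCc1c(C)cccc1C(=O)O`
F9 | step 2 | 2,2'-(ethane-1,2-diyl)bis(3-methylbenzoyl chloride) | `O=C(Cl)c1cccc(C)c1CCc1c(C)cccc1C(=O)Cl`
A1 | alternative 1 | 1,2-bis(1-hydroxy-2,5,5,8a-tetramethyldecahydronaphthalen-1-yl)ethyne, trans-fused, alkynyl axial on C9 and C9' | `O[C@@]1(C#C[C@]2(O)[C@H](C)CC[C@H]3C(C)(C)CCC[C@]23C)[C@H](C)CC[C@H]2C(C)(C)CCC[C@]12C`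
A2 | alternative 1 | trans-2,5,5,8a-tetramethyloctahydronaphthalen-1(2H)-one (C9 ketone of the decalin half) | `O=C1[C@H](C)CC[C@H]2C(C)(C)CCC[C@]12C`
A3 | alternative 1 | dilithium acetylide | `[Li]C#C[Li]`
A4 | alternative 2 | (3E,7E)-3,8-dimethyl-1,10-bis(2,6,6-trimethyl-3-oxocyclohexyl)deca-3,7-diene, C5 and C5' set, C10 epimers | `CC1C(=O)CCC(C)(C)[C@@H]1CC/C(C)=C/CC/C=C(C)/CC[C@H]1C(C)(C)CCC(=O)C1C`
A5 | alternative 2 | (3E,7E)-3,8-dimethyldeca-3,7-diene-1,10-diylbis(magnesium bromide) | `Br[Mg]CC/C(C)=C/CC/C=C(C)/CC[Mg]Br`
A6 | alternative 2 | 2,4,4-trimethylcyclohex-2-en-1-one | `CC1=CC(C)(C)CCC1=O`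
A7 | alternative 2 | copper monobromide–dimethyl sulfide complex CuBr·SMe2 | `[Cu+].[Br-].CSC`
A8 | alternative 3 | tetracyclic diene with a formyl group on C6 and C6' | `C(CC1=C(C)C[C@H](C=O)[C@H]2C(C)(C)CCC[C@]12C)C1=C(C)C[C@H](C=O)[C@H]2C(C)(C)CCC[C@]12C`
A9 | alternative 3 | acyclic bis-trienal: two (E)-enals, each tethered through C4–C1 to a C7=C8–C9=C10 diene, the dienes joined at C9 and C9' by the C11–C11' bridge | `O=C/C=C/C(C)(C)CCC/C(C)=C(/C(C)=C)CCC(\C(C)=C)=C(\C)CCCC(C)(C)/C=C/C=O`
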